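Price each given number before you integrate anything.

- oak: electrophile 0.020 M; nucleophile 1.50 equiv; free base 3.00 equiv; protic impurity 0.400 mM; time 3.0 min
- alder: electrophile 0.020 M; nucleophile 1.50 equiv; free base 4.50 equiv; protic impurity 0.400 mM; time 3.0 min

1. part of the electrophile that has reacted at the end, oak
2. part of the electrophile that has reacted at the end, alder
3. what raising the equivalents of free base from its lowest to its highest value here does to the part of the electrophile that has reacted (changes below 5 percentage points count as none) (it falls / no change / it rises)

    electrophile + nucleophile → acid set free + target (k1 = 0.373 M⁻¹ s⁻¹)
    nucleophile + acid set free ⇌ protonated nucleophile, settled at all times (K2 = 14600 M⁻¹)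
    acid set free + free base ⇌ salt of the base, settled at all times (K3 = 2.81 × 10⁵ M⁻¹)
    nucleophile + target → over-reaction product (k4 = 0.151 M⁻¹ s⁻¹)
    electrophile + protic impurity → quenched substrate (k5 = 9.05 M⁻¹ s⁻¹)
    acid set free → by-product carried off (k6 = 0.00169 s⁻¹)

- I took the acid constants first. I set the acid split S as the base-binding constant times [free base], over the nucleophile-binding constant times [nucleophile]. At the charge it stood at 38.5 in oak and 57.7 in alder. Counting the whole electrophile charge as acid, I estimated 5.06 × 10⁻⁴ M of protonated nucleophile in oak, hardly any of its charge, so I dropped both constants and expected no change with base.
- The acid-loss step has a half-life of 6.8 min, but it works on free acid, 1.19 × 10⁻⁶ M at that count in oak, so I dropped it too.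
- With electrophile at its charge, the impurity had a half-life of 0.0638 min, shorter than the 1.0 min half-life of electrophile by coupling, so I let the impurity take its whole charge at the start: 2.00% of the electrophile.
- I kept the coupling and over-reaction constants. I carried their ratio, the selectivity factor s = 0.405. Nucleophile multiplies both steps and cancels, so with x the electrophile left of what the quench spared, target over the same base is x to the power s, minus x, over one minus s.
- That left 1.53 nucleophile per spared electrophile. Integrating with one nucleophile spent per coupling left 25.5%; with two it left 40.0%.
- To join the ends, the curve at the first x gave a cost of 1.28 nucleophile per coupling. Integrating at that cost left 29.5%, so I committed to 71.1% reacted in both flasks.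
- The forecast gave 72% for oak (69% to 75%) and 72.3% for alder (69% to 75%), with no change, since “The base binds the acid far more strongly than the nucleophile does”. Mine stood lower.
- The simulation gave 72.2% for oak and 72.2% for alder, a shift of 0.083 percentage points: no change. At 3.00 min, protonated nucleophile stood at 1.90 × 10⁻⁴ M in oak and 1.16 × 10⁻⁴ M in alder, with free nucleophile at 40.6% and 40.7% of its charge. In oak, with 27.8% of electrophile left, s gave 52.2% of target, and the flask held 52.2%. A flask like oak but with 0.900 equiv of nucleophile kept 47.5% of electrophile; s gave 43.0% of target, and that flask held 43.0%.

All constants are made up; the flask was simulated.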